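**Retrosynthetic overview** (ring A = methoxy/hydroxy ring, ring B = central ring, ring C = the hydroxybenzyl ring on B)
1. The two phenolic C–O bonds on rings A and B are cut back to C–H: each is the only C–H on its ring with no ortho neighbour, so Ir C–H borylation/oxidation finds exactly these two. This C–O formation is the centre of the route.
2. The two ring-A benzyl C–C bonds go back to 4-hydroxybenzyl alcohol, added in the same flask once the new OH has turned ring A into a resorcinol monoether.
3. ArCH2–CH2Ar goes back to 3-vinylanisole (as its 9-BBN adduct) and an aryl bromide (B-alkyl Suzuki).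
4. Ring B–CH2–ring C goes back to 3-bromobenzyl bromide and the Grignard reagent of TIPS-protected 4-bromophenol.
5. No ring is built: all five benzene rings are bought and joined in the order C–B, then A, then the two outer hydroxybenzyl rings.

Assumption: the target has no stereocentre and no stereogenic double bond; it is achiral, so there is no configuration to set or protect.

**Step 1**
Reactants: 1 (4-bromophenoxy)triisopropylsilane; 2 3-bromobenzyl bromide
Product: 4 [4-(3-bromobenzyl)phenoxy]triisopropylsilane, via [4-(triisopropylsilyloxy)phenyl]magnesium bromide 3 (not isolated)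
Conditions: i. Mg (I2 cat.), THF, 45 °C; ii. 2, CuI (5 mol%), THF, −20 → 0 °C
Reagents that add atoms: none
Why: Copper-catalysed Kumada-type C(sp2)–C(sp3) coupling: the arylcopper species formed from 3 displaces the benzylic bromide of 2 far faster than anything touches its aryl bromide, and the TIPS ether is inert to Mg and Cu.

**Step 2**
Reactants: 5 3-vinylanisole (1-ethenyl-3-methoxybenzene); 4 [4-(3-bromobenzyl)phenoxy]triisopropylsilane
Product: 7 triisopropyl(4-{3-[2-(3-methoxyphenyl)ethyl]benzyl}phenoxy)silane, via 9-[2-(3-methoxyphenyl)ethyl]-9-borabicyclo[3.3.1]nonane 6 (not isolated)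
Conditions: i. 9-BBN, THF, 0 °C → rt; ii. 4, Pd(dppf)Cl2 (3 mol%), aq. K3PO4, THF, 60 °C
Reagents that add atoms: none
Why: B-alkyl Suzuki–Miyaura coupling: 9-BBN adds anti-Markovnikov to the styrene and the primary alkylborane 6 transmetallates cleanly to the aryl–Pd–Br from 4 under Pd(dppf)/phosphate, while the methyl ether and the base-robust TIPS ether are left alone.

**Step 3**
Reactants: 7 triisopropyl(4-{3-[2-(3-methoxyphenyl)ethyl]benzyl}phenoxy)silane; 8 4-hydroxybenzyl alcohol
Product: 12 2,4-bis(4-hydroxybenzyl)-3-{2-[3-hydroxy-5-(4-hydroxybenzyl)phenyl]ethyl}-5-methoxyphenol (CNP0204120.0), via triisopropyl{4-[3-(2-{3-methoxy-5-(4,4,5,5-tetramethyl-1,3,2-dioxaborolan-2-yl)phenyl}ethyl)-5-(4,4,5,5-tetramethyl-1,3,2-dioxaborolan-2-yl)benzyl]phenoxy}silane 9 (not isolated), via 3-methoxy-5-(2-{3-hydroxy-5-[4-(triisopropylsilyloxy)benzyl]phenyl}ethyl)phenol 10 (not isolated), via 2,4-bis(4-hydroxybenzyl)-3-(2-{3-hydroxy-5-[4-(triisopropylsilyloxy)benzyl]phenyl}ethyl)-5-methoxyphenol 11 (not isolated)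
Conditions: i. [Ir(OMe)(cod)]2 (2 mol%), dtbpy (4 mol%), B2pin2 (2.2 equiv), THF, 80 °C, then volatiles off; ii. Oxone (2.2 equiv KHSO5), acetone/H2O, rt; iii. 8 (2.1 equiv, added over 3 h), 45 °C; iv. KF, 40 °C
Reagents that add atoms: potassium peroxymonosulfate (active salt of Oxone), [K+].[O-]S(=O)(=O)OO
Why: Proposed new method: an oxidant-to-acid relay in one flask, in which sterically controlled Ir-catalysed C–H borylation reaches only the one C–H on ring A and the one on ring B that have no ortho substituent (ring C is shut by its para-alkyl and bulky OTIPS groups), Oxone then turns both C–B bonds into C–O bonds by 1,2-aryl shift of the peroxyborate, the KHSO4 it leaves ionises 8 to the 4-hydroxybenzyl cation (protonated p-quinone methide), which attacks the new resorcinol-monoether ring at its two positions that are ortho to one oxygen and para to the other (the CH between the oxygens is flanked on both sides, and rings B and C lack the second oxygen donor and are far less nucleophilic), and HF made from KF and the same bisulfate finally removes the TIPS group; the closest known reactions are the one-pot Ir C–H borylation/Oxone phenol synthesis and the acid-catalysed Friedel–Crafts hydroxybenzylation of resorcinols, which have not been run as a relay.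

**Compound list**
1 | (4-bromophenoxy)triisopropylsilane | CC(C)[Si](C(C)C)(C(C)C)Oc1ccc(Br)cc1 | starting material
2 | 3-bromobenzyl bromide | BrCc1cccc(Br)c1 | starting material
3 | [4-(triisopropylsilyloxy)phenyl]magnesium bromide | CC(C)[Si](C(C)C)(C(C)C)Oc1ccc([Mg]Br)cc1 | intermediate (not isolated)
4 | [4-(3-bromobenzyl)phenoxy]triisopropylsilane | CC(C)[Si](C(C)C)(C(C)C)Oc1ccc(Cc2cccc(Br)c2)cc1 | intermediate
5 | 3-vinylanisole | COc1cccc(C=C)c1 | starting material
6 | 9-[2-(3-methoxyphenyl)ethyl]-9-borabicyclo[3.3.1]nonane | COc1cccc(CCB2C3CCCC2CCC3)c1 | intermediate (not isolated)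
7 | triisopropyl(4-{3-[2-(3-methoxyphenyl)ethyl]benzyl}phenoxy)silane | COc1cccc(CCc2cccc(Cc3ccc(O[Si](C(C)C)(C(C)C)C(C)C)cc3)c2)c1 | intermediate
8 | 4-hydroxybenzyl alcohol | OCc1ccc(O)cc1 | starting material
9 | bis(pinacolboronate) of 7 (Bpin at C5 of the methoxy ring and at C5 of the central ring) | COc1cc(B2OC(C)(C)C(C)(C)O2)cc(CCc2cc(B3OC(C)(C)C(C)(C)O3)cc(Cc3ccc(O[Si](C(C)C)(C(C)C)C(C)C)cc3)c2)c1 | intermediate (not isolated)
10 | 3-methoxy-5-(2-{3-hydroxy-5-[4-(triisopropylsilyloxy)benzyl]phenyl}ethyl)phenol | COc1cc(O)cc(CCc2cc(O)cc(Cc3ccc(O[Si](C(C)C)(C(C)C)C(C)C)cc3)c2)c1 | intermediate (not isolated)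
11 | 2,4-bis(4-hydroxybenzyl)-3-(2-{3-hydroxy-5-[4-(triisopropylsilyloxy)benzyl]phenyl}ethyl)-5-methoxyphenol | COc1cc(O)c(Cc2ccc(O)cc2)c(CCc2cc(O)cc(Cc3ccc(O[Si](C(C)C)(C(C)C)C(C)C)cc3)c2)c1Cc1ccc(O)cc1 | intermediate (not isolated)
12 | 2,4-bis(4-hydroxybenzyl)-3-{2-[3-hydroxy-5-(4-hydroxybenzyl)phenyl]ethyl}-5-methoxyphenol | COc1cc(O)c(Cc2ccc(O)cc2)c(CCc2cc(O)cc(Cc3ccc(O)cc3)c2)c1Cc1ccc(O)cc1 | target

**Step count and risks**
Total steps: 3. Longest linear sequence: 3 (1 → 4 → 7 → 12). Steps most likely to fail, most to least: 3, 2, 1.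

Step 3 (the proposed relay) can fail by over-oxidation of the new phenols, or by slow or unselective benzylation in the acidic aqueous flask. The fallback uses known chemistry only and sets out from 7. The same Ir-catalysed borylation gives 9, standard NaOH/H2O2 oxidation gives 10, and TBAF in THF gives, after chromatography, the triphenol 3-{2-[3-hydroxy-5-(4-hydroxybenzyl)phenyl]ethyl}-5-methoxyphenol F1. F1 is alkylated twice with 4-methoxybenzyl alcohol (Sc(OTf)3 cat., MeNO2, rt), a benzyl donor with no free phenol, to give 2,4-bis(4-methoxybenzyl)-3-{2-[3-hydroxy-5-(4-hydroxybenzyl)phenyl]ethyl}-5-methoxyphenol F2. NaSEt in DMF at 130 °C then cleaves the two anisyl methyl ethers but not the ring-A methyl ether, because that ring is already a phenoxide and would have to leave as a dianion (the known self-terminating behaviour of thiolate demethylation on 3,5-dioxygenated rings). The fallback comes back to the route at 12.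

Step 2 can fail by partial loss of the aryl silyl ether in hot aqueous phosphate or by protodeboronation of 6. The fallback sets out from 4: Sonogashira coupling with 3-ethynylanisole (Pd(PPh3)2Cl2, CuI, Et3N, 60 °C, amine base only) gives triisopropyl(4-{3-[(3-methoxyphenyl)ethynyl]benzyl}phenoxy)silane F3, and H2 over Pd/C in EtOAc saturates the alkyne. It comes back at 7.

Step 1 can fail by halogen–metal exchange and Wurtz homocoupling of 2. The fallback sets out from 1: the Grignard reagent 3 is added to 3-bromobenzaldehyde (THF, 0 °C) to give (3-bromophenyl)[4-(triisopropylsilyloxy)phenyl]methanol F4 (racemic; the stereocentre is removed at once), and ionic hydrogenation with Et3SiH/TFA in CH2Cl2 at 0 °C reduces the benzylic alcohol. It comes back at 4.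

**Further compounds**
F1 | step 3 | 3-{2-[3-hydroxy-5-(4-hydroxybenzyl)phenyl]ethyl}-5-methoxyphenol | COc1cc(O)cc(CCc2cc(O)cc(Cc3ccc(O)cc3)c2)c1
F2 | step 3 | 2,4-bis(4-methoxybenzyl)-3-{2-[3-hydroxy-5-(4-hydroxybenzyl)phenyl]ethyl}-5-methoxyphenol | COc1cc(O)c(Cc2ccc(OC)cc2)c(CCc2cc(O)cc(Cc3ccc(O)cc3)c2)c1Cc1ccc(OC)cc1
F3 | step 2 | triisopropyl(4-{3-[(3-methoxyphenyl)ethynyl]benzyl}phenoxy)silane | COc1cccc(C#Cc2cccc(Cc3ccc(O[Si](C(C)C)(C(C)C)C(C)C)cc3)c2)c1
F4 | step 1 | (3-bromophenyl)[4-(triisopropylsilyloxy)phenyl]methanol (racemic) | OC(c1cccc(Br)c1)c1ccc(O[Si](C(C)C)(C(C)C)C(C)C)cc1
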